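**Strategy.** The isoflavone is cut at the bond between C3 of the pyranone ring (ring C) and C1′ of the 4-hydroxy-3-prenylphenyl ring (ring B). Because C3 lies α to the C4 carbonyl and C2 is only a one-carbon bridge to O1, ring C need not exist when this bond is made. C3 is introduced as the methyl carbon of a tris-MOM-protected 3,5-diprenylphloroacetophenone. A palladium-catalysed enolate α-arylation with MOM-protected 4-bromo-2-prenylphenol forges the C3–C1′ bond and gives a deoxybenzoin that already carries all three prenyl groups. C2 is then inserted with DMF dimethyl acetal, and one acid treatment closes ring C and frees all phenols.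

Key step: step 5

Remark 1: the target has no stereocentre and no stereogenic double bond (each alkene ends in two methyl groups), so it is one achiral compound and no step has to control configuration.

Remark 2: species that differ from a product only in how many identical MOM groups have been attached or removed are not numbered. The enaminones are drawn as E isomers; the geometry of this push–pull double bond is of no consequence for the ring closure.

**Step 1**
Reactants: 1 2,4,6-trihydroxyacetophenone
Product: 3 1-[2,4,6-trihydroxy-3,5-bis(3-methylbut-2-en-1-yl)phenyl]ethan-1-one, via monoprenyl ketone 2 (not isolated)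
Conditions: prenyl bromide (2.1 equiv), 10% aq. KOH, 0 °C to rt; then dilute HCl to pH 3
Reagents that add atoms: prenyl bromide (1-bromo-3-methylbut-2-ene), CC(C)=CCBr
Why: C-alkylation of an acylphloroglucinol polyanion in aqueous alkali (the known C-prenylation of acylphloroglucinols), in which water solvates the oxygens and directs the soft allylic bromide to the two free ring carbons C3 and C5.

**Step 2**
Reactants: 3 1-[2,4,6-trihydroxy-3,5-bis(3-methylbut-2-en-1-yl)phenyl]ethan-1-one
Product: 4 1-[2,4,6-tris(methoxymethoxy)-3,5-bis(3-methylbut-2-en-1-yl)phenyl]ethan-1-one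
Conditions: NaH (3.3 equiv), DMF, 0 °C; MOMCl (3.5 equiv), 0 °C to rt
Reagents that add atoms: chloromethyl methyl ether (MOMCl), COCCl
Why: Williamson-type O-alkylation of the three phenoxides with a hard electrophile, with the base held at three equivalents so that the methyl ketone is not enolised and the base-stable prenyl groups are untouched.

**Step 3**
Reactants: 5 4-bromophenol
Product: 6 4-bromo-2-(3-methylbut-2-en-1-yl)phenol
Conditions: NaH (1.05 equiv), toluene, 0 °C; prenyl bromide (1.1 equiv), rt
Reagents that add atoms: prenyl bromide (1-bromo-3-methylbut-2-ene), CC(C)=CCBr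
Why: ortho-C-alkylation of a sodium phenoxide in a non-polar solvent, where the tight ion pair shields oxygen and the para position is blocked by bromine, so the prenyl group should enter next to the OH.

**Step 4**
Reactants: 6 4-bromo-2-(3-methylbut-2-en-1-yl)phenol
Product: 7 4-bromo-1-(methoxymethoxy)-2-(3-methylbut-2-en-1-yl)benzene
Conditions: NaH (1.1 equiv), THF, 0 °C; MOMCl (1.2 equiv), 0 °C to rt
Reagents that add atoms: chloromethyl methyl ether (MOMCl), COCCl
Why: Williamson-type O-alkylation of the phenoxide, which removes the acidic OH that would otherwise consume base and deactivate the bromide in the coupling.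

**Step 5**
Reactants: 4 1-[2,4,6-tris(methoxymethoxy)-3,5-bis(3-methylbut-2-en-1-yl)phenyl]ethan-1-one; 7 4-bromo-1-(methoxymethoxy)-2-(3-methylbut-2-en-1-yl)benzene
Product: 8 2-[4-(methoxymethoxy)-3-(3-methylbut-2-en-1-yl)phenyl]-1-[2,4,6-tris(methoxymethoxy)-3,5-bis(3-methylbut-2-en-1-yl)phenyl]ethan-1-one
Conditions: 7 (1.05 equiv), Pd2(dba)3 (2 mol %), XPhos (5 mol %), NaOtBu (1.3 equiv), toluene, 80 °C, argon
Reagents that add atoms: none
Why: Pd(0)/XPhos inserts into the C–Br bond of 7, NaOtBu converts the only enolisable position of 4 (the acetyl CH3, the future C3) into its enolate, transmetalation gives an arylpalladium C-enolate, and reductive elimination forms the C(sp3)–C(sp2) bond that becomes C3–C1′. The reaction type is the palladium-catalysed α-arylation of an aryl methyl ketone with an aryl bromide (Buchwald–Hartwig-type enolate arylation), a known reaction applied here to a new pair of partners. No ring is closed and no stereocentre is created, so neither a mode of closure nor a stereocontrol element is involved. The step needs monoarylation, which the two ortho MOM-oxy groups flanking the carbonyl and the bulky biarylphosphine should secure by hindering palladation of the more crowded product enolate. It also needs chemoselectivity for C–Br over the three trisubstituted prenyl alkenes, which are poor partners for carbopalladation. Finally the protecting groups must be inert, which holds because MOM acetals are stable to alkoxide and no free OH remains to be O-arylated or to quench the enolate.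

**Step 6**
Reactants: 8 2-[4-(methoxymethoxy)-3-(3-methylbut-2-en-1-yl)phenyl]-1-[2,4,6-tris(methoxymethoxy)-3,5-bis(3-methylbut-2-en-1-yl)phenyl]ethan-1-one
Product: 9 (E)-3-(dimethylamino)-2-[4-(methoxymethoxy)-3-(3-methylbut-2-en-1-yl)phenyl]-1-[2,4,6-tris(methoxymethoxy)-3,5-bis(3-methylbut-2-en-1-yl)phenyl]prop-2-en-1-one
Conditions: DMF-DMA (5 equiv), toluene, 100 °C
Reagents that add atoms: N,N-dimethylformamide dimethyl acetal (DMF-DMA), COC(OC)N(C)C
Why: formamide-acetal condensation (aminomethylenation) at the doubly activated benzylic methylene, the standard one-carbon insertion that turns a deoxybenzoin into an isoflavone precursor, under neutral conditions that leave MOM acetals and prenyl groups alone.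

**Step 7**
Reactants: 9 (E)-3-(dimethylamino)-2-[4-(methoxymethoxy)-3-(3-methylbut-2-en-1-yl)phenyl]-1-[2,4,6-tris(methoxymethoxy)-3,5-bis(3-methylbut-2-en-1-yl)phenyl]prop-2-en-1-one
Product: 11 euchrenone b1 (5,7-dihydroxy-3-[4-hydroxy-3-(3-methylbut-2-en-1-yl)phenyl]-6,8-bis(3-methylbut-2-en-1-yl)-4H-chromen-4-one), via tetrahydroxy enaminone 10 (not isolated)
Conditions: HCl (ca. 1 M in MeOH), 0 °C to rt, stopped at full conversion; aq. NaHCO3 work-up
Reagents that add atoms: none
Why: acid-catalysed acetal exchange removes the four MOM groups as dimethoxymethane and a freed ortho-phenol (the two are equivalent by symmetry) adds to the protonated vinylogous amide and expels dimethylamine (enaminone-to-chromone cyclocondensation), while brief exposure to dilute acid at room temperature should spare the prenyl groups.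

**Compound list**

1 | 2,4,6-trihydroxyacetophenone (phloroacetophenone) | CC(=O)c1c(O)cc(O)cc1O | starting material
2 | 1-[2,4,6-trihydroxy-3-(3-methylbut-2-en-1-yl)phenyl]ethan-1-one | CC(=O)c1c(O)cc(O)c(CC=C(C)C)c1O | intermediate (not isolated)
3 | 1-[2,4,6-trihydroxy-3,5-bis(3-methylbut-2-en-1-yl)phenyl]ethan-1-one | CC(=O)c1c(O)c(CC=C(C)C)c(O)c(CC=C(C)C)c1O | intermediate
4 | 1-[2,4,6-tris(methoxymethoxy)-3,5-bis(3-methylbut-2-en-1-yl)phenyl]ethan-1-one | CC(=O)c1c(OCOC)c(CC=C(C)C)c(OCOC)c(CC=C(C)C)c1OCOC | intermediate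
5 | 4-bromophenol | Oc1ccc(Br)cc1 | starting material
6 | 4-bromo-2-(3-methylbut-2-en-1-yl)phenol | CC(C)=CCc1cc(Br)ccc1O | intermediate
7 | 4-bromo-1-(methoxymethoxy)-2-(3-methylbut-2-en-1-yl)benzene | CC(C)=CCc1cc(Br)ccc1OCOC | intermediate
8 | 2-[4-(methoxymethoxy)-3-(3-methylbut-2-en-1-yl)phenyl]-1-[2,4,6-tris(methoxymethoxy)-3,5-bis(3-methylbut-2-en-1-yl)phenyl]ethan-1-one | COCOc1ccc(CC(=O)c2c(OCOC)c(CC=C(C)C)c(OCOC)c(CC=C(C)C)c2OCOC)cc1CC=C(C)C | intermediate
9 | (E)-3-(dimethylamino)-2-[4-(methoxymethoxy)-3-(3-methylbut-2-en-1-yl)phenyl]-1-[2,4,6-tris(methoxymethoxy)-3,5-bis(3-methylbut-2-en-1-yl)phenyl]prop-2-en-1-one | CN(C)/C=C(/C(=O)c1c(OCOC)c(CC=C(C)C)c(OCOC)c(CC=C(C)C)c1OCOC)c1ccc(OCOC)c(CC=C(C)C)c1 | intermediate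
10 | (E)-3-(dimethylamino)-2-[4-hydroxy-3-(3-methylbut-2-en-1-yl)phenyl]-1-[2,4,6-trihydroxy-3,5-bis(3-methylbut-2-en-1-yl)phenyl]prop-2-en-1-one | CN(C)/C=C(/C(=O)c1c(O)c(CC=C(C)C)c(O)c(CC=C(C)C)c1O)c1ccc(O)c(CC=C(C)C)c1 | intermediate (not isolated)
11 | euchrenone b1, 5,7-dihydroxy-3-[4-hydroxy-3-(3-methylbut-2-en-1-yl)phenyl]-6,8-bis(3-methylbut-2-en-1-yl)-4H-chromen-4-one | CC(C)=CCc1cc(-c2coc3c(CC=C(C)C)c(O)c(CC=C(C)C)c(O)c3c2=O)ccc1O | target

**Step count.** Total: 7 steps. Longest linear sequence: 5 steps (1, 2, 5, 6, 7); steps 3 and 4 form the second branch.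

**Steps most likely to fail**

Step 5. Oxidative addition to the electron-rich bromide may be slow, enolate formation and transmetalation at the doubly ortho-substituted ketone may be sluggish, and a second arylation or palladium-hydride migration of prenyl double bonds may compete. The fallback sets out from 3 and 7 and returns to the route at 11; it forms the same C3–C1′ bond by an sp2–sp2 coupling. Compound 3 is protected only twice (MOMCl, iPr2NEt, CH2Cl2) to give 1-[2-hydroxy-4,6-bis(methoxymethoxy)-3,5-bis(3-methylbut-2-en-1-yl)phenyl]ethan-1-one F1. DMF-DMA converts it into the o-hydroxyaryl enaminone F2. Iodine and pyridine in CHCl3 at 0 °C should effect iodination and ring closure to the 3-iodochromone F3. Bromide 7 is turned by Br/Li exchange (n-BuLi, THF, −78 °C) and iPrOBpin into the aryl pinacol boronate F4. Suzuki–Miyaura coupling of F3 with F4 (Pd(dppf)Cl2, K2CO3, DME/H2O, 80 °C) should give the tris-MOM isoflavone F5, and HCl in MeOH then gives 11.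

Step 7. The liberated hydroxyl groups may add under acid catalysis to the neighbouring prenyl double bonds (chroman formation), or the hindered acetals may be lost incompletely. The fallback sets out from 3 and 6 and returns at 11; it replaces acid-labile by fluoride-labile protection. SEMCl and NaH convert 3 into the tris-SEM ketone F6 and 6 into the SEM-protected aryl bromide F7. The α-arylation of step 5 should join them to the tetra-SEM deoxybenzoin F8, and DMF-DMA gives the tetra-SEM enaminone F9. TBAF in DMPU at 60 °C, followed by an acetic acid work-up, should then remove all four SEM groups and let 10 close to 11 without any strong acid.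

Step 1. Control over the degree and site of alkylation may be poor: the reaction may stop at one prenyl group, run on to geminal dialkylation with loss of aromaticity, or go to oxygen. The fallback sets out from 1 and returns at 4; it places the two prenyl groups by cross-coupling at pre-set positions. N-Iodosuccinimide (2.1 equiv, MeCN, 0 °C) should give 1-(2,4,6-trihydroxy-3,5-diiodophenyl)ethan-1-one F10. NaH and MOMCl give 1-[3,5-diiodo-2,4,6-tris(methoxymethoxy)phenyl]ethan-1-one F11. A double Stille coupling with tributyl(3-methylbut-2-en-1-yl)stannane (Pd(PPh3)4, CuI, CsF, DMF, 80 °C) should then give 4.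

**Further compounds**

F1 | step 5 | 1-[2-hydroxy-4,6-bis(methoxymethoxy)-3,5-bis(3-methylbut-2-en-1-yl)phenyl]ethan-1-one | CC(=O)c1c(O)c(CC=C(C)C)c(OCOC)c(CC=C(C)C)c1OCOC
F2 | step 5 | (E)-3-(dimethylamino)-1-[2-hydroxy-4,6-bis(methoxymethoxy)-3,5-bis(3-methylbut-2-en-1-yl)phenyl]prop-2-en-1-one | CN(C)/C=C/C(=O)c1c(O)c(CC=C(C)C)c(OCOC)c(CC=C(C)C)c1OCOC
F3 | step 5 | 3-iodo-5,7-bis(methoxymethoxy)-6,8-bis(3-methylbut-2-en-1-yl)-4H-chromen-4-one | COCOc1c(CC=C(C)C)c(OCOC)c2c(=O)c(I)coc2c1CC=C(C)C
F4 | step 5 | 2-[4-(methoxymethoxy)-3-(3-methylbut-2-en-1-yl)phenyl]-4,4,5,5-tetramethyl-1,3,2-dioxaborolane | COCOc1ccc(B2OC(C)(C)C(C)(C)O2)cc1CC=C(C)C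
F5 | step 5 | 5,7-bis(methoxymethoxy)-3-[4-(methoxymethoxy)-3-(3-methylbut-2-en-1-yl)phenyl]-6,8-bis(3-methylbut-2-en-1-yl)-4H-chromen-4-one | COCOc1ccc(-c2coc3c(CC=C(C)C)c(OCOC)c(CC=C(C)C)c(OCOC)c3c2=O)cc1CC=C(C)C
F6 | step 7 | 1-[3,5-bis(3-methylbut-2-en-1-yl)-2,4,6-tris{[2-(trimethylsilyl)ethoxy]methoxy}phenyl]ethan-1-one | CC(=O)c1c(OCOCC[Si](C)(C)C)c(CC=C(C)C)c(OCOCC[Si](C)(C)C)c(CC=C(C)C)c1OCOCC[Si](C)(C)C
F7 | step 7 | {2-[(4-bromo-2-(3-methylbut-2-en-1-yl)phenoxy)methoxy]ethyl}trimethylsilane | CC(C)=CCc1cc(Br)ccc1OCOCC[Si](C)(C)C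
F8 | step 7 | 2-[3-(3-methylbut-2-en-1-yl)-4-{[2-(trimethylsilyl)ethoxy]methoxy}phenyl]-1-[3,5-bis(3-methylbut-2-en-1-yl)-2,4,6-tris{[2-(trimethylsilyl)ethoxy]methoxy}phenyl]ethan-1-one | C[Si](C)(C)CCOCOc1ccc(CC(=O)c2c(OCOCC[Si](C)(C)C)c(CC=C(C)C)c(OCOCC[Si](C)(C)C)c(CC=C(C)C)c2OCOCC[Si](C)(C)C)cc1CC=C(C)C
F9 | step 7 | (E)-3-(dimethylamino)-2-[3-(3-methylbut-2-en-1-yl)-4-{[2-(trimethylsilyl)ethoxy]methoxy}phenyl]-1-[3,5-bis(3-methylbut-2-en-1-yl)-2,4,6-tris{[2-(trimethylsilyl)ethoxy]methoxy}phenyl]prop-2-en-1-one | CN(C)/C=C(/C(=O)c1c(OCOCC[Si](C)(C)C)c(CC=C(C)C)c(OCOCC[Si](C)(C)C)c(CC=C(C)C)c1OCOCC[Si](C)(C)C)c1ccc(OCOCC[Si](C)(C)C)c(CC=C(C)C)c1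
F10 | step 1 | 1-(2,4,6-trihydroxy-3,5-diiodophenyl)ethan-1-one | CC(=O)c1c(O)c(I)c(O)c(I)c1O
F11 | step 1 | 1-[3,5-diiodo-2,4,6-tris(methoxymethoxy)phenyl]ethan-1-one | CC(=O)c1c(OCOC)c(I)c(OCOC)c(I)c1OCOC
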